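The route rests on cutting the C3=C4 olefin of the lactone ring (O1, C2, C3, C4, C5, C6) by ring-closing metathesis. This cis double bond sits between the acyl carbon C2 and the homoallylic carbinol C6, so the acrylate of a C6 homoallylic alcohol closes the ring, fixes the Z geometry and loses only ethene in one operation. The precursor is an acyclic acrylate diene in which O4' and O6' are locked in an acetonide inherited from a commercial statin side-chain building block and O2' is silylated, which leaves O6 as the single acylation site; C2' and C6 come from two reagent-controlled allylborations.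

Key step: step 9

Remark: locants follow the target (lactone O1, C2 to C6; side chain C1' to C21' with hydroxyls on C2', C4', C6'); (−)-Ipc2B(allyl) is assumed to be used as its commercial pentane solution.

Step 1
Reactants: 1 tert-butyl 2-[(4R,6S)-6-(hydroxymethyl)-2,2-dimethyl-1,3-dioxan-4-yl]acetate
Product: 2 tert-butyl 2-[(4R,6S)-2,2-dimethyl-6-{[(trifluoromethanesulfonyl)oxy]methyl}-1,3-dioxan-4-yl]acetate
Conditions: Tf2O, 2,6-lutidine, CH2Cl2, −78 °C
Reagents that add atoms: trifluoromethanesulfonic anhydride, O=S(=O)(OS(=O)(=O)C(F)(F)F)C(F)(F)F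
Why: O-Sulfonylation of the unhindered primary alcohol with Tf2O and a hindered pyridine base at −78 °C should give the primary alkyl triflate without disturbing the acetonide, the tert-butyl ester or either stereocentre, and the triflate is carried on at once without purification.

Step 2
Reactants: 2 tert-butyl 2-[(4R,6S)-2,2-dimethyl-6-{[(trifluoromethanesulfonyl)oxy]methyl}-1,3-dioxan-4-yl]acetate; 3 tetradecylmagnesium chloride
Product: 4 tert-butyl 2-[(4R,6R)-2,2-dimethyl-6-pentadecyl-1,3-dioxan-4-yl]acetate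
Conditions: CuBr·SMe2 (10 mol%), Et2O/THF, −40 °C to 0 °C
Reagents that add atoms: none
Why: Copper-catalysed alkyl–alkyl cross-coupling of a primary triflate with an alkyl Grignard reagent should install the C15 chain far faster than the Grignard reagent can attack the hindered tert-butyl ester, and it leaves the C6' and C4' centres untouched.

Step 3
Reactants: 4 tert-butyl 2-[(4R,6R)-2,2-dimethyl-6-pentadecyl-1,3-dioxan-4-yl]acetate
Product: 5 2-[(4R,6R)-2,2-dimethyl-6-pentadecyl-1,3-dioxan-4-yl]acetaldehyde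
Conditions: i-Bu2AlH (1.1 equiv), CH2Cl2, −78 °C; MeOH, then aqueous potassium sodium tartrate
Reagents that add atoms: none
Why: One equivalent of i-Bu2AlH at −78 °C should stop at the tetrahedral aluminium hemiacetal of the tert-butyl ester, which collapses to the aldehyde only on work-up (partial ester reduction), and the β-alkoxy aldehyde has no α-stereocentre to lose.

Step 4
Reactants: 5 2-[(4R,6R)-2,2-dimethyl-6-pentadecyl-1,3-dioxan-4-yl]acetaldehyde
Product: 7 (2S)-1-[(4S,6R)-2,2-dimethyl-6-pentadecyl-1,3-dioxan-4-yl]pent-4-en-2-ol, via borinate ester 6 (not isolated)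
Conditions: (−)-Ipc2B(allyl) (1 M in pentane), Et2O, −78 °C; then 3 M NaOH, 30% H2O2, 0 °C to rt
Reagents that add atoms: (−)-B-allyldiisopinocampheylborane [Ipc groups from (+)-α-pinene], C=CCB([C@@H]1C[C@@H]2C[C@H]([C@H]1C)C2(C)C)[C@@H]1C[C@@H]2C[C@H]([C@H]1C)C2(C)C
Why: Brown asymmetric allylboration through a chair six-membered transition state, in which the (+)-α-pinene-derived reagent should add allyl to the Si face of the aldehyde under reagent control and so set C2' (2S in 7) syn to the oxygen on C4', the borinate being cleaved by the oxidative work-up.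

Step 5
Reactants: 7 (2S)-1-[(4S,6R)-2,2-dimethyl-6-pentadecyl-1,3-dioxan-4-yl]pent-4-en-2-ol
Product: 8 tert-butyl{[(2S)-1-[(4R,6R)-2,2-dimethyl-6-pentadecyl-1,3-dioxan-4-yl]pent-4-en-2-yl]oxy}dimethylsilane
Conditions: TBSCl, imidazole, DMF, rt
Reagents that add atoms: tert-butyldimethylsilyl chloride, CC(C)(C)[Si](C)(C)Cl
Why: Silyl ether formation on the secondary alcohol masks O2' so that the later C6 hydroxyl is the only free alcohol, and the group should survive ozonolysis, allylboration, acylation and metathesis.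

Step 6
Reactants: 8 tert-butyl{[(2S)-1-[(4R,6R)-2,2-dimethyl-6-pentadecyl-1,3-dioxan-4-yl]pent-4-en-2-yl]oxy}dimethylsilane
Product: 10 (3R)-3-[(tert-butyldimethylsilyl)oxy]-4-[(4R,6R)-2,2-dimethyl-6-pentadecyl-1,3-dioxan-4-yl]butanal, via secondary ozonide 9 (not isolated)
Conditions: O3, CH2Cl2, −78 °C; then PPh3, −78 °C to rt
Reagents that add atoms: ozone, [O-][O+]=O
Why: Ozonolysis of the terminal olefin with reductive PPh3 work-up should give the one-carbon-shorter β-silyloxy aldehyde (C6 aldehyde) without touching the acetonide or the silyl ether, and the aldehyde is used crude to avoid β-elimination.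

Step 7
Reactants: 10 (3R)-3-[(tert-butyldimethylsilyl)oxy]-4-[(4R,6R)-2,2-dimethyl-6-pentadecyl-1,3-dioxan-4-yl]butanal
Product: 12 (4S,6S)-6-[(tert-butyldimethylsilyl)oxy]-7-[(4R,6R)-2,2-dimethyl-6-pentadecyl-1,3-dioxan-4-yl]hept-1-en-4-ol, via borinate ester 11 (not isolated)
Conditions: (−)-Ipc2B(allyl) (1 M in pentane), Et2O, −78 °C; then 3 M NaOH, 30% H2O2, 0 °C to rt
Reagents that add atoms: (−)-B-allyldiisopinocampheylborane [Ipc groups from (+)-α-pinene], C=CCB([C@@H]1C[C@@H]2C[C@H]([C@H]1C)C2(C)C)[C@@H]1C[C@@H]2C[C@H]([C@H]1C)C2(C)C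
Why: A second Brown allylboration with the same reagent should again deliver allyl to the Si face under reagent control, setting C6 (4S in 12) syn to the silyloxy group on C2' while introducing C5, C4 and the terminal olefin.

Step 8
Reactants: 12 (4S,6S)-6-[(tert-butyldimethylsilyl)oxy]-7-[(4R,6R)-2,2-dimethyl-6-pentadecyl-1,3-dioxan-4-yl]hept-1-en-4-ol
Product: 13 (4S,6R)-6-[(tert-butyldimethylsilyl)oxy]-7-[(4R,6R)-2,2-dimethyl-6-pentadecyl-1,3-dioxan-4-yl]hept-1-en-4-yl prop-2-enoate
Conditions: acryloyl chloride, Et3N, DMAP (cat.), CH2Cl2, 0 °C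
Reagents that add atoms: acryloyl chloride, C=CC(=O)Cl
Why: O-Acylation (esterification) of the only free hydroxyl with acryloyl chloride under DMAP catalysis should give the acrylate, which brings in C2 and C3 and completes the diene without affecting any stereocentre.

Step 9
Reactants: 13 (4S,6R)-6-[(tert-butyldimethylsilyl)oxy]-7-[(4R,6R)-2,2-dimethyl-6-pentadecyl-1,3-dioxan-4-yl]hept-1-en-4-yl prop-2-enoate
Product: 14 (6S)-6-{(2R)-2-[(tert-butyldimethylsilyl)oxy]-3-[(4R,6R)-2,2-dimethyl-6-pentadecyl-1,3-dioxan-4-yl]propyl}-5,6-dihydro-2H-pyran-2-one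
Conditions: second-generation Grubbs catalyst RuCl2(=CHPh)(H2IMes)(PCy3) (5 mol%), CH2Cl2 (0.005 M), 40 °C
Reagents that add atoms: none
Why: The ruthenium benzylidene should load onto the unhindered allyl terminus at C4, and the resulting alkylidene then adds across the tethered acrylate in a [2+2] step and cycloreverts from the ruthenacyclobutane to join C3 to C4 with release of ethene. The closest known reaction type is ring-closing olefin metathesis of acrylates of homoallylic alcohols to 5,6-dihydro-2H-pyran-2-ones. The six-membered lactone ring (O1, C2, C3, C4, C5, C6) closes by metathesis of a 1,7-diene held together by the C6–O1–C2 ester tether, and the ring size enforces the Z geometry of C3=C4. No stereocentre is formed, so C6 and C2' are carried through unchanged from the allylborations. The step needs ring closure to outrun intermolecular cross-metathesis and carbonyl chelation of the carbene, which high dilution, warm CH2Cl2 and the presence of only one terminal olefin and one acrylate (every other oxygen is blocked as acetonide or silyl ether) should secure; Ti(OiPr)4 can be added if turnover is slow.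

Step 10
Reactants: 14 (6S)-6-{(2R)-2-[(tert-butyldimethylsilyl)oxy]-3-[(4R,6R)-2,2-dimethyl-6-pentadecyl-1,3-dioxan-4-yl]propyl}-5,6-dihydro-2H-pyran-2-one
Product: 15 (6S)-6-[(2R,4R,6R)-2,4,6-trihydroxyhenicosyl]-5,6-dihydro-2H-pyran-2-one
Conditions: 48% aqueous HF, MeCN, 0 °C to rt
Reagents that add atoms: none
Why: Aqueous HF in acetonitrile should hydrolyse the acetonide and cleave the silyl ether in one acidic global deprotection, without the basic conditions that would open the lactone or promote oxa-Michael addition of the C2' hydroxyl to the enoate, so all four stereocentres are delivered unchanged.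

Compound list
1 | tert-butyl 2-[(4R,6S)-6-(hydroxymethyl)-2,2-dimethyl-1,3-dioxan-4-yl]acetate | OC[C@@H]1C[C@H](CC(=O)OC(C)(C)C)OC(C)(C)O1 | starting material
2 | tert-butyl 2-[(4R,6S)-2,2-dimethyl-6-{[(trifluoromethanesulfonyl)oxy]methyl}-1,3-dioxan-4-yl]acetate | O=S(=O)(OC[C@@H]1C[C@H](CC(=O)OC(C)(C)C)OC(C)(C)O1)C(F)(F)F | intermediate
3 | tetradecylmagnesium chloride | CCCCCCCCCCCCCC[Mg]Cl | starting material
4 | tert-butyl 2-[(4R,6R)-2,2-dimethyl-6-pentadecyl-1,3-dioxan-4-yl]acetate | CCCCCCCCCCCCCCC[C@@H]1C[C@H](CC(=O)OC(C)(C)C)OC(C)(C)O1 | intermediate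
5 | 2-[(4R,6R)-2,2-dimethyl-6-pentadecyl-1,3-dioxan-4-yl]acetaldehyde | CCCCCCCCCCCCCCC[C@@H]1C[C@H](CC=O)OC(C)(C)O1 | intermediate
6 | (2S)-1-[(4S,6R)-2,2-dimethyl-6-pentadecyl-1,3-dioxan-4-yl]pent-4-en-2-yl diisopinocampheylborinate (Ipc groups from (+)-α-pinene; not isolated) | CCCCCCCCCCCCCCC[C@@H]1C[C@H](C[C@@H](OB([C@@H]2C[C@@H]3C[C@H]([C@H]2C)C3(C)C)[C@@H]2C[C@@H]3C[C@H]([C@H]2C)C3(C)C)CC=C)OC(C)(C)O1 | intermediate
7 | (2S)-1-[(4S,6R)-2,2-dimethyl-6-pentadecyl-1,3-dioxan-4-yl]pent-4-en-2-ol | CCCCCCCCCCCCCCC[C@@H]1C[C@H](C[C@@H](O)CC=C)OC(C)(C)O1 | intermediate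
8 | tert-butyl{[(2S)-1-[(4R,6R)-2,2-dimethyl-6-pentadecyl-1,3-dioxan-4-yl]pent-4-en-2-yl]oxy}dimethylsilane | CCCCCCCCCCCCCCC[C@@H]1C[C@H](C[C@@H](O[Si](C)(C)C(C)(C)C)CC=C)OC(C)(C)O1 | intermediate
9 | 3-{(2R)-2-[(tert-butyldimethylsilyl)oxy]-3-[(4R,6R)-2,2-dimethyl-6-pentadecyl-1,3-dioxan-4-yl]propyl}-1,2,4-trioxolane (secondary ozonide of 8; trioxolane carbon configuration undefined; not isolated) | CCCCCCCCCCCCCCC[C@@H]1C[C@H](C[C@@H](O[Si](C)(C)C(C)(C)C)CC2OCOO2)OC(C)(C)O1 | intermediate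
10 | (3R)-3-[(tert-butyldimethylsilyl)oxy]-4-[(4R,6R)-2,2-dimethyl-6-pentadecyl-1,3-dioxan-4-yl]butanal | CCCCCCCCCCCCCCC[C@@H]1C[C@H](C[C@@H](O[Si](C)(C)C(C)(C)C)CC=O)OC(C)(C)O1 | intermediate
11 | (4S,6S)-6-[(tert-butyldimethylsilyl)oxy]-7-[(4R,6R)-2,2-dimethyl-6-pentadecyl-1,3-dioxan-4-yl]hept-1-en-4-yl diisopinocampheylborinate (Ipc groups from (+)-α-pinene; not isolated) | CCCCCCCCCCCCCCC[C@@H]1C[C@H](C[C@@H](O[Si](C)(C)C(C)(C)C)C[C@@H](OB([C@@H]2C[C@@H]3C[C@H]([C@H]2C)C3(C)C)[C@@H]2C[C@@H]3C[C@H]([C@H]2C)C3(C)C)CC=C)OC(C)(C)O1 | intermediate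
12 | (4S,6S)-6-[(tert-butyldimethylsilyl)oxy]-7-[(4R,6R)-2,2-dimethyl-6-pentadecyl-1,3-dioxan-4-yl]hept-1-en-4-ol | CCCCCCCCCCCCCCC[C@@H]1C[C@H](C[C@@H](O[Si](C)(C)C(C)(C)C)C[C@@H](O)CC=C)OC(C)(C)O1 | intermediate
13 | (4S,6R)-6-[(tert-butyldimethylsilyl)oxy]-7-[(4R,6R)-2,2-dimethyl-6-pentadecyl-1,3-dioxan-4-yl]hept-1-en-4-yl prop-2-enoate | CCCCCCCCCCCCCCC[C@@H]1C[C@H](C[C@@H](O[Si](C)(C)C(C)(C)C)C[C@@H](OC(=O)C=C)CC=C)OC(C)(C)O1 | intermediate
14 | (6S)-6-{(2R)-2-[(tert-butyldimethylsilyl)oxy]-3-[(4R,6R)-2,2-dimethyl-6-pentadecyl-1,3-dioxan-4-yl]propyl}-5,6-dihydro-2H-pyran-2-one | CCCCCCCCCCCCCCC[C@@H]1C[C@H](C[C@@H](O[Si](C)(C)C(C)(C)C)C[C@@H]2CC=CC(=O)O2)OC(C)(C)O1 | intermediate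
15 | (6S)-6-[(2R,4R,6R)-2,4,6-trihydroxyhenicosyl]-5,6-dihydro-2H-pyran-2-one | CCCCCCCCCCCCCCC[C@@H](O)C[C@@H](O)C[C@@H](O)C[C@@H]1CC=CC(=O)O1 | target

Total step count: 10. Longest linear sequence: 10 steps (from 1).

Steps most likely to fail

Step 2 (copper-catalysed coupling). The β-oxygenated triflate may decompose, or the Grignard reagent may add to the ester before the coupling takes place. The fallback sets out from 1 and changes the C–C bond construction to olefination and reduction. Parikh–Doering oxidation (SO3·pyridine, DMSO, i-Pr2NEt, CH2Cl2, 0 °C) should give the aldehyde tert-butyl 2-[(4R,6S)-6-formyl-2,2-dimethyl-1,3-dioxan-4-yl]acetate F1. Wittig olefination with the ylide from tetradecyltriphenylphosphonium bromide and NaN(SiMe3)2 (THF, −78 °C) should give the alkene tert-butyl 2-[(4R,6S)-2,2-dimethyl-6-[(1Z)-pentadec-1-en-1-yl]-1,3-dioxan-4-yl]acetate F2. Hydrogenation (H2, Pd/C, EtOAc) then comes back to the route at 4.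

Step 3 (partial reduction). The hindered tert-butyl ester may be over-reduced to the alcohol or may react incompletely. The fallback sets out from 4 and replaces the partial reduction by a full reduction and re-oxidation. LiAlH4 (THF, 0 °C) should give the alcohol 2-[(4S,6R)-2,2-dimethyl-6-pentadecyl-1,3-dioxan-4-yl]ethan-1-ol F3, and Dess–Martin periodinane (NaHCO3, CH2Cl2) then comes back to the route at 5.

Step 9 (ring-closing metathesis). Intermolecular cross-metathesis to oligomers, or chelation of the ruthenium carbene by the ester carbonyl, may outcompete ring closure. The fallback sets out from 12 and closes the same C3=C4 bond by a ring-closing Horner–Wadsworth–Emmons olefination. Esterification with 2-(diethoxyphosphoryl)acetic acid (DCC, DMAP, CH2Cl2) should give the phosphonoacetate (4S,6R)-6-[(tert-butyldimethylsilyl)oxy]-7-[(4R,6R)-2,2-dimethyl-6-pentadecyl-1,3-dioxan-4-yl]hept-1-en-4-yl 2-(diethoxyphosphoryl)acetate F4. Ozonolysis (O3, CH2Cl2, −78 °C; then PPh3) should give the aldehyde (3R,5R)-5-[(tert-butyldimethylsilyl)oxy]-6-[(4R,6R)-2,2-dimethyl-6-pentadecyl-1,3-dioxan-4-yl]-1-oxohexan-3-yl 2-(diethoxyphosphoryl)acetate F5. Masamune–Roush conditions (LiCl, i-Pr2NEt, MeCN, high dilution, rt) then come back to the route at 14.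

Further compounds
F1 | step 2 | tert-butyl 2-[(4R,6S)-6-formyl-2,2-dimethyl-1,3-dioxan-4-yl]acetate | O=C[C@@H]1C[C@H](CC(=O)OC(C)(C)C)OC(C)(C)O1
F2 | step 2 | tert-butyl 2-[(4R,6S)-2,2-dimethyl-6-[(1Z)-pentadec-1-en-1-yl]-1,3-dioxan-4-yl]acetate | CCCCCCCCCCCCC/C=C\[C@@H]1C[C@H](CC(=O)OC(C)(C)C)OC(C)(C)O1
F3 | step 3 | 2-[(4S,6R)-2,2-dimethyl-6-pentadecyl-1,3-dioxan-4-yl]ethan-1-ol | CCCCCCCCCCCCCCC[C@@H]1C[C@H](CCO)OC(C)(C)O1
F4 | step 9 | (4S,6R)-6-[(tert-butyldimethylsilyl)oxy]-7-[(4R,6R)-2,2-dimethyl-6-pentadecyl-1,3-dioxan-4-yl]hept-1-en-4-yl 2-(diethoxyphosphoryl)acetate | CCCCCCCCCCCCCCC[C@@H]1C[C@H](C[C@@H](O[Si](C)(C)C(C)(C)C)C[C@@H](OC(=O)CP(=O)(OCC)OCC)CC=C)OC(C)(C)O1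
F5 | step 9 | (3R,5R)-5-[(tert-butyldimethylsilyl)oxy]-6-[(4R,6R)-2,2-dimethyl-6-pentadecyl-1,3-dioxan-4-yl]-1-oxohexan-3-yl 2-(diethoxyphosphoryl)acetate | CCCCCCCCCCCCCCC[C@@H]1C[C@H](C[C@@H](O[Si](C)(C)C(C)(C)C)C[C@@H](OC(=O)CP(=O)(OCC)OCC)CC=O)OC(C)(C)O1
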